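## The problem

Phlorofucofuroeckol A 25 has no stereocentre; its difficulty is regiochemical. Three phloroglucinol-derived rings are fused in line, ring A to ring B through a 1,4-dioxin and ring B to ring C through a furan, and two 3,5-dihydroxyphenoxy rings (P1 on ring A, P2 on ring C) complete the molecule. The atoms are labelled a1 (O–P1), a2 (OH), a3 (H), a4 (OH), a5 and a6 (dioxin oxygens, a5 facing b6 and a6 facing b1); b1 (dioxin O), b2 (OH), b3 (H), b4 (furan O), b5 (bonded to c6), b6 (dioxin O); c1 (furan O), c2 (O–P2), c3 (OH), c4 (H), c5 (OH), c6. Every ring has near-equivalent positions (b3 and b5, c4 and c6, the two orientations of ring A across the dioxin), so each bond must be placed by something stronger than the weak bias of a polyalkoxyarene. The only inter-ring C–C bond, b5–c6, lies between four oxygen-bearing carbons and is the hardest bond to make from two aromatic partners. The nine phenols make the target and any free catechol intermediate sensitive to air and base, so the oxygens are carried as methyl ethers and released last, and aryl halides are kept away from hydrogenolysis. The enabling feature is ring B: oxygens at b4 and b6 flank b5 and another sits at b2, the pattern of a 5-oxygenated cyclohexane-1,3-dione, whose C-2 is the only nucleophilic carbon and whose two carbonyls are equivalent; the last oxygen, b1, is then alpha to a ketone. The price is a beta-methoxy ketone that can lose methanol, plus transient stereocentres at b2 and b1 that control nothing and vanish on aromatization.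

## Retrosynthesis

**Release of the phenols.** The nine O–CH3 bonds of nonamethyl ether 24 are cut last to give 25. Methyl ethers are preferred to benzyl ethers because the building blocks are sold methylated and the route carries aryl iodides and bromides that exclude hydrogenolysis. The forward reaction must cleave nine aryl methyl ethers and leave four diaryl ether, one furan and two dioxin C–O bonds intact.

**Ring P1.** The a1–O–aryl bond of 24 is cut to phenol 22 and 1-iodo-3,5-dimethoxybenzene 23. Carrying ring P1 on the ring A partner from the start would remove the group at a1 that is needed to activate and orient the dioxin formation, so the ring is attached late. The forward reaction is an O-arylation of a phenol flanked by two oxygens.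

**Oxygen at a1.** Phenol 22 comes from aldehyde 20 through formate 21; the C–CHO bond is exchanged for C–O. The formyl group therefore serves twice, first as activator for ring A attachment and then as latent oxygen.

**Dioxin.** In 20 the bond b6–O–a5 is cut first, giving bromo phenol 19, and then b1–O–a6, giving catechol 15 and fluoro aldehyde 18. A one-flask double coupling of 15 with an ortho-dihalide would give both orientations of ring A. The stepwise order uses the formyl-activated fluoride for an intermolecular substitution by the more accessible b1 oxygen and leaves the hindered b6 oxygen for an intramolecular closure.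

**Ring A partner.** Aldehyde 18 comes from 2-bromo-1-fluoro-3,5-dimethoxybenzene 17 and this from 1-fluoro-3,5-dimethoxybenzene 16. Bromine enters by electrophilic substitution para to a methoxy group, and the formyl group by lithiation of the remaining position beside fluorine. Both reactions are simple and each has one preferred site.

**Catechol of ring B.** Catechol 15 is the enol tautomer of 1,2-dione 14, which comes from alpha-hydroxy ketone 13 and this from ketone 12 by cutting the b1–O bond. On an aromatic ring B the new oxygen could go ortho (b1) or para (b3) to the phenol; on the ketone only b1 carries a proton that leads to a stable enolate. No oxidant is needed for the aromatization itself.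

**Key disconnection.** Ketone 12 is cut at b5–c6 and at the furan bond b4–O into iodophenol 8 and 5-methoxycyclohexane-1,3-dione 10. A biaryl coupling of two fully substituted arenes is thereby replaced by C-arylation of a symmetric 1,3-dione, and the furan closes by condensation of the neighbouring phenol with either of two equivalent carbonyls. The two precursors have 16 and 7 carbons against 23 in 12. The forward reaction must arylate carbon and not oxygen, and must not cost the beta-methoxy group.

**Dione.** Dione 10 comes from 5-methoxyresorcinol 9 by saturating one ring double bond.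

**Ring C partner.** Iodophenol 8 is cut at the acetal to 7, at the c2–O–aryl bond to phenol 5 and (3,5-dimethoxyphenyl)boronic acid 6, at the c2 oxygen through formate 4 to aldehyde 3, and at the acetal and the C–I bond to 2-hydroxy-4,6-dimethoxybenzaldehyde 1 by way of 2. Iodine is introduced first, on the simple aldehyde where the chelated phenol directs it, and not after ether formation, where ring P2 (a phloroglucinol triether) and position c4 would compete. The ether is then formed under oxidative copper conditions that spare the iodide.

## Roads not taken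

**Alternative 1:** Both phenoxy rings are grown on the finished core by benzannulation. The cut removes three C–C bonds of each ring P. In the forward key step the bis(ethynyl ether) A2, which carries ethynyl groups on the a1 and c2 oxygens of the pentamethylated core, is heated with 3-ethoxycyclobut-2-en-1-one A3. Cyclobutenone A3 opens on heating, adds across each triple bond of A2, and each adduct opens and recloses to a six-membered ring, so that both oxygens carry a 3-ethoxy-5-hydroxyphenyl group in A1. Merits: no copper O-arylation of a doubly flanked phenol is needed, the meta,meta pattern of each new ring follows from the mechanism, and both rings form in one operation. Weak points: the plan does not address the core at all, so b5–c6, the furan and the oriented dioxin must still be made by another strategy. Aryl ethynyl ethers of 2,6-dioxygenated phenols need two steps each on a late intermediate and are thermally fragile, and two benzannulations must succeed on one molecule of A2. Compared with the chosen plan it spends at least three late steps where the chosen plan spends two single couplings (steps 4 and 15). It is better in avoiding the late hindered O-arylation of 22; against this the chosen plan sets a catalyst system made for hindered phenols and the early, cheap introduction of ring P2.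

**Alternative 2:** Ring C is closed last by a Dieckmann-type condensation on a benzofuran. The cut is c4–c5. In the forward sense keto ester A5, carrying a 1-aryloxy-2-oxopropyl chain on furan C-2 and a methyl ester on furan C-3, is treated with base. The methyl ketone enolate attacks the ester and the ring so formed enolizes to the resorcinol A4. Merits: no hindered C–C coupling, an unambiguous ring C, and c3 and c5 oxygens that arrive at the right oxidation level, so no redox adjustment of ring B is needed; in this respect it is better than the chosen plan. Weak points: A5 must be assembled on the complete dioxin core, so the sequence is long and linear and the key step comes at the end on the most valuable material. The more acidic site of A5 is the methine between furan, aryloxy group and ketone, whose enolate is unproductive. The chosen plan sets against this a convergent union of two small fragments that forms the same ring fusion in one step.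

**Alternative 3:** The dibenzofuran is formed from a quinone and an aryloxyphloroglucinol. The cuts are b5–c6 and O–c1. In the forward sense the triol A8, 2-(3,5-dimethoxyphenoxy)benzene-1,3,5-triol, adds under acid through c6 to carbon b5 of quinone A7, and the hydroquinone oxygen at b4 condenses onto c1 to give A6. Merits: it is the shortest road; ring B arrives aromatic with b1–OH free and ring A, its bromide and ring P1 already in place. A8 is symmetric, so c4 and c6 do not compete. If the addition were selective it would beat the chosen plan in step count. Weak points: quinone A7 offers b3 and b5 as two similar acceptor positions, one beside methoxy and one beside aryloxy, and the bias between them is small. The electron-rich A8 can reduce A7 instead of adding to it. The free c3 and c5 phenols of A6 would compete in the later dioxin closure. The chosen plan pays with extra steps (alpha-oxidation, aromatization) and with the beta-methoxy elimination risk, and obtains in return a b5 position fixed by the symmetry of the dione.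

Key step: step 7

Remark: iodination of 1 is taken to occur at C-3, beside the chelated hydroxyl, as halogenation of the corresponding acetophenone does; a NOE experiment on 2 would confirm this before material is committed.
Remark: bromination of 16 is taken to occur at C-2, para to one methoxy group and beside fluorine, as halogenation of other 5-substituted 1,3-dimethoxybenzenes does.
Remark: chiral intermediates are racemic and drawn as one enantiomer; their stereocentres disappear in step 9.

## Route

Step 1
Reactants: 1 2-hydroxy-4,6-dimethoxybenzaldehyde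
Product: 2 2-hydroxy-3-iodo-4,6-dimethoxybenzaldehyde
Conditions: NIS, TFA (cat.), MeCN, 0 °C to rt
Reagents that add atoms: N-iodosuccinimide, O=C1CCC(=O)N1I
Why: Electrophilic aromatic iodination: the hydrogen-bonded phenol directs to its only free ortho position C-3, while C-5 is crowded by two methoxy groups.

Step 2
Reactants: 2 2-hydroxy-3-iodo-4,6-dimethoxybenzaldehyde
Product: 3 3-iodo-4,6-dimethoxy-2-(methoxymethoxy)benzaldehyde
Conditions: MOMCl, i-Pr2NEt, CH2Cl2, 0 to 40 °C
Reagents that add atoms: chloromethyl methyl ether, COCCl
Why: O-Alkylation of the phenol as an acetal keeps the future furan oxygen (c1) distinct from the oxygen generated beside it in step 3; the acetal withstands buffered peracid and copper and leaves with dilute acid.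

Step 3
Reactants: 3 3-iodo-4,6-dimethoxy-2-(methoxymethoxy)benzaldehyde
Product: 5 3-iodo-4,6-dimethoxy-2-(methoxymethoxy)phenol, via aryl formate 4 (not isolated)
Conditions: mCPBA, NaHCO3, CH2Cl2, 0 °C to rt; aq. NaHCO3 wash; then K2CO3 (cat.), MeOH, rt
Reagents that add atoms: 3-chloroperbenzoic acid, OOC(=O)c1cccc(Cl)c1
Why: Baeyer–Villiger (Dakin-type) oxidation: the trioxygenated aryl group migrates in preference to hydride and the formate is methanolysed, turning the formyl carbon into the c2 oxygen; peracid oxidation of an aryl iodide needs strong acid and is not expected under buffered conditions.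

Step 4
Reactants: 5 3-iodo-4,6-dimethoxy-2-(methoxymethoxy)phenol; 6 (3,5-dimethoxyphenyl)boronic acid
Product: 7 2-(3,5-dimethoxyphenoxy)-4-iodo-1,5-dimethoxy-3-(methoxymethoxy)benzene
Conditions: Cu(OAc)2 (1 equiv), pyridine, 4 Å MS, CH2Cl2, O2 (1 atm), rt
Reagents that add atoms: none
Why: Chan–Lam oxidative O-arylation with Cu(OAc)2, a divalent copper salt that oxygen keeps in that state, runs at room temperature, leaves the aryl iodide untouched (an Ullmann coupling would not) and is known for phenols with two ortho substituents.

Step 5
Reactants: 7 2-(3,5-dimethoxyphenoxy)-4-iodo-1,5-dimethoxy-3-(methoxymethoxy)benzene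
Product: 8 2-(3,5-dimethoxyphenoxy)-6-iodo-3,5-dimethoxyphenol
Conditions: HCl (cat.), MeOH, 40 °C
Reagents that add atoms: none
Why: Acid-catalysed acetal exchange removes the methoxymethyl group; aryl methyl ethers, the diaryl ether and the iodide are inert.

Step 6
Reactants: 9 5-methoxybenzene-1,3-diol (5-methoxyresorcinol)
Product: 10 5-methoxycyclohexane-1,3-dione
Conditions: H2 (4 atm), Rh/Al2O3 (5%), NaOH (1.05 equiv), H2O, rt; then HCl to pH 3, 0 °C
Reagents that add atoms: none
Why: Partial catalytic hydrogenation of a resorcinol monoanion, the standard route to cyclohexane-1,3-diones: reduction stops at the delocalized dione enolate, which is neither reduced further nor able to expel methoxide; 10 is liberated cold and used at once.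

Step 7
Reactants: 8 2-(3,5-dimethoxyphenoxy)-6-iodo-3,5-dimethoxyphenol; 10 5-methoxycyclohexane-1,3-dione
Product: 12 (3RS)-6-(3,5-dimethoxyphenoxy)-3,7,9-trimethoxy-3,4-dihydrodibenzo[b,d]furan-1(2H)-one, via C-arylated dione 11 (not isolated)
Conditions: CuI (20 mol %), L-proline (40 mol %), K2CO3, DMSO, 80 °C, Ar; then 1 M HCl to pH 2; TsOH·H2O (cat.), CH2Cl2, rt
Reagents that add atoms: none
Why: CuI with L-proline gives a monovalent copper species that inserts into the C–I bond at c6, the potassium diketonate of 10 binds through C-2 and reductive elimination forms b5–c6, giving 11. The closest known reaction type is the CuI/amino acid C-arylation of 1,3-dicarbonyl compounds with aryl iodides, combined with the furan annulation of 2-(2-hydroxyaryl)-1,3-diones. The furan closes by 5-exo-trig addition of the c1 phenol oxygen to a dione carbonyl (hemiketal) and loss of water under mild acid, forming b4–O. No stereocentre is created: C-3 only becomes stereogenic because the two arms of ring B now differ, so 12 is racemic and nothing needs control. Site selectivity is secured by the symmetry of 10 (one nucleophilic carbon, two equivalent carbonyls) and by the fact that only the hydroxyl ortho to the new bond can reach a carbonyl. C- over O-arylation is expected from the copper-bound diketonate, and cross- over self-coupling from an excess of 10 and the doubly flanked phenoxide of 8. The methoxy group is retained because under base ring B stays a dione monoanion that cannot undergo E1cB elimination, and the enone is only formed in the acid stage at room temperature.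

Step 8
Reactants: 12 (3RS)-6-(3,5-dimethoxyphenoxy)-3,7,9-trimethoxy-3,4-dihydrodibenzo[b,d]furan-1(2H)-one
Product: 13 (2S*,3R*)-6-(3,5-dimethoxyphenoxy)-2-hydroxy-3,7,9-trimethoxy-3,4-dihydrodibenzo[b,d]furan-1(2H)-one (racemic trans isomer; some cis isomer may accompany it)
Conditions: NaN(SiMe3)2, THF, −78 °C; then 3-phenyl-2-(phenylsulfonyl)oxaziridine, −78 °C; aq. NH4Cl
Reagents that add atoms: 3-phenyl-2-(phenylsulfonyl)oxaziridine, O=S(=O)(c1ccccc1)N1OC1c1ccccc1
Why: Kinetic deprotonation of the vinylogous ester at the alpha-prime carbon C-2 (deprotonation at C-4 would break the furan conjugation) and oxygen transfer from the sulfonyloxaziridine (Davis oxidation); the oxidant should approach anti to the neighbouring methoxy group, but both diastereomers converge in step 9, and at −78 °C loss of methoxide from the enolate is slow.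

Step 9
Reactants: 13 (2S*,3R*)-6-(3,5-dimethoxyphenoxy)-2-hydroxy-3,7,9-trimethoxy-3,4-dihydrodibenzo[b,d]furan-1(2H)-one
Product: 15 6-(3,5-dimethoxyphenoxy)-3,7,9-trimethoxydibenzo[b,d]furan-1,2-diol, via 1,2-dione 14 (not isolated)
Conditions: DMP, CH2Cl2, 0 °C; aq. Na2S2O3/NaHCO3; then Et3N (cat.), CH2Cl2, rt, Ar; aq. Na2S2O4 wash
Reagents that add atoms: none
Why: Dess–Martin oxidation gives the 1,2-dione, which is the keto tautomer of the catechol: enolization at C-3 and then at C-4 aromatizes ring B without change of oxidation level and erases both stereocentres; the dithionite wash returns any ortho-quinone formed by over-oxidation.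

Step 10
Reactants: 16 1-fluoro-3,5-dimethoxybenzene
Product: 17 2-bromo-1-fluoro-3,5-dimethoxybenzene
Conditions: NBS, MeCN, 0 °C to rt
Reagents that add atoms: N-bromosuccinimide, O=C1CCC(=O)N1Br
Why: Electrophilic aromatic bromination para to one methoxy group and ortho to the other, at the position beside the small fluorine; the position between the two methoxy groups is more hindered and lacks a para methoxy group.

Step 11
Reactants: 17 2-bromo-1-fluoro-3,5-dimethoxybenzene
Product: 18 3-bromo-2-fluoro-4,6-dimethoxybenzaldehyde
Conditions: LiN(i-Pr)2, THF, −78 °C; then DMF, −78 °C; aq. NH4Cl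
Reagents that add atoms: N,N-dimethylformamide, CN(C)C=O
Why: Directed ortho-lithiation with a lithium amide removes the most acidic ring proton, the one between fluorine and methoxy, without bromine–lithium exchange, and DMF formylates the aryllithium; at −78 °C the ortho-fluoro aryllithium does not lose LiF.

Step 12
Reactants: 15 6-(3,5-dimethoxyphenoxy)-3,7,9-trimethoxydibenzo[b,d]furan-1,2-diol; 18 3-bromo-2-fluoro-4,6-dimethoxybenzaldehyde
Product: 19 3-bromo-2-{[6-(3,5-dimethoxyphenoxy)-1-hydroxy-3,7,9-trimethoxydibenzo[b,d]furan-2-yl]oxy}-4,6-dimethoxybenzaldehyde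
Conditions: K2CO3 (1.1 equiv), DMSO, 80 °C, Ar
Reagents that add atoms: none
Why: Nucleophilic aromatic substitution of the fluoride ortho to the formyl group and beside bromine (both methoxy groups of 18 are meta to the attacked carbon); the b1 phenoxide is hydrogen-bonded by b6–OH and less hindered than the bay-region b6 oxygen beside the c5 methoxy group, so ring A should be fixed with a6 on b1.

Step 13
Reactants: 19 3-bromo-2-{[6-(3,5-dimethoxyphenoxy)-1-hydroxy-3,7,9-trimethoxydibenzo[b,d]furan-2-yl]oxy}-4,6-dimethoxybenzaldehyde
Product: 20 core aldehyde with the 1,4-dioxin closed between rings A and B (a1 CHO; OMe at a2 a4 b2 c3 c5; 3,5-dimethoxyphenoxy at c2)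
Conditions: CuI (10 mol %), N,N-dimethylglycine (30 mol %), Cs2CO3, dioxane, 90 °C, Ar
Reagents that add atoms: none
Why: Intramolecular Ullmann diaryl ether synthesis: monovalent copper inserts into the a5–Br bond and the b6 phenoxide closes the six-membered dioxin; the amino acid ligand allows 90 °C, which limits base-induced aryl migration in 19.

Step 14
Reactants: 20 core aldehyde (a1 CHO)
Product: 22 core phenol (a1 OH; otherwise as 20), via aryl formate 21 (not isolated)
Conditions: mCPBA, CH2Cl2, 0 °C; aq. NaHCO3 wash; then K2CO3 (cat.), MeOH, rt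
Reagents that add atoms: 3-chloroperbenzoic acid, OOC(=O)c1cccc(Cl)c1
Why: Baeyer–Villiger (Dakin) oxidation of an aryl aldehyde with two ortho oxygens, then methanolysis of the formate; the formyl group that activated step 12 becomes the a1 oxygen.

Step 15
Reactants: 22 core phenol (a1 OH); 23 1-iodo-3,5-dimethoxybenzene
Product: 24 nona-O-methylphlorofucofuroeckol A
Conditions: CuI (10 mol %), picolinic acid (20 mol %), K3PO4, DMSO, 90 °C, Ar
Reagents that add atoms: none
Why: Ullmann-type O-arylation with CuI and picolinic acid, conditions developed for phenols flanked by two ortho substituents; 22 carries no halide, so only cross-coupling is possible.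

Step 16
Reactants: 24 nona-O-methylphlorofucofuroeckol A
Product: 25 phlorofucofuroeckol A
Conditions: BBr3 (excess), CH2Cl2, −78 °C to rt; MeOH then H2O, Ar
Reagents that add atoms: none
Why: Lewis-acid cleavage of the nine aryl methyl ethers by BBr3; diaryl ether, furan and dioxin C–O bonds are not cleaved; the polyphenol is worked up and stored under argon.

## Compound list

1 | 2-hydroxy-4,6-dimethoxybenzaldehyde | O=Cc1c(O)cc(OC)cc1OC | starting material
2 | 2-hydroxy-3-iodo-4,6-dimethoxybenzaldehyde | O=Cc1c(O)c(I)c(OC)cc1OC | intermediate
3 | 3-iodo-4,6-dimethoxy-2-(methoxymethoxy)benzaldehyde | O=Cc1c(OCOC)c(I)c(OC)cc1OC | intermediate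
4 | 3-iodo-4,6-dimethoxy-2-(methoxymethoxy)phenyl formate (not isolated) | O=COc1c(OCOC)c(I)c(OC)cc1OC | intermediate
5 | 3-iodo-4,6-dimethoxy-2-(methoxymethoxy)phenol | Oc1c(OCOC)c(I)c(OC)cc1OC | intermediate
6 | (3,5-dimethoxyphenyl)boronic acid | OB(O)c1cc(OC)cc(OC)c1 | starting material
7 | 2-(3,5-dimethoxyphenoxy)-4-iodo-1,5-dimethoxy-3-(methoxymethoxy)benzene | COCOc1c(Oc2cc(OC)cc(OC)c2)c(OC)cc(OC)c1I | intermediate
8 | 2-(3,5-dimethoxyphenoxy)-6-iodo-3,5-dimethoxyphenol | COc1cc(OC)c(Oc2cc(OC)cc(OC)c2)c(O)c1I | intermediate
9 | 5-methoxybenzene-1,3-diol (5-methoxyresorcinol) | COc1cc(O)cc(O)c1 | starting material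
10 | 5-methoxycyclohexane-1,3-dione | COC1CC(=O)CC(=O)C1 | intermediate
11 | 2-[3-(3,5-dimethoxyphenoxy)-2-hydroxy-4,6-dimethoxyphenyl]-5-methoxycyclohexane-1,3-dione (keto–enol tautomers, no fixed configuration; not isolated) | COC1CC(=O)C(c2c(O)c(Oc3cc(OC)cc(OC)c3)c(OC)cc2OC)C(=O)C1 | intermediate
12 | (3RS)-6-(3,5-dimethoxyphenoxy)-3,7,9-trimethoxy-3,4-dihydrodibenzo[b,d]furan-1(2H)-one (racemic, R enantiomer drawn) | CO[C@H]1CC(=O)c2c(C1)oc1c(Oc3cc(OC)cc(OC)c3)c(OC)cc(OC)c21 | intermediate
13 | (2S*,3R*)-6-(3,5-dimethoxyphenoxy)-2-hydroxy-3,7,9-trimethoxy-3,4-dihydrodibenzo[b,d]furan-1(2H)-one (racemic, trans; 2S,3R enantiomer drawn) | CO[C@H]1[C@H](O)C(=O)c2c(C1)oc1c(Oc3cc(OC)cc(OC)c3)c(OC)cc(OC)c21 | intermediate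
14 | (3RS)-6-(3,5-dimethoxyphenoxy)-3,7,9-trimethoxy-3,4-dihydrodibenzo[b,d]furan-1,2-dione (racemic, one enantiomer drawn; not isolated) | CO[C@H]1C(=O)C(=O)c2c(C1)oc1c(Oc3cc(OC)cc(OC)c3)c(OC)cc(OC)c21 | intermediate
15 | 6-(3,5-dimethoxyphenoxy)-3,7,9-trimethoxydibenzo[b,d]furan-1,2-diol | COc1cc2oc3c(Oc4cc(OC)cc(OC)c4)c(OC)cc(OC)c3c2c(O)c1O | intermediate
16 | 1-fluoro-3,5-dimethoxybenzene | COc1cc(F)cc(OC)c1 | starting material
17 | 2-bromo-1-fluoro-3,5-dimethoxybenzene | COc1cc(OC)c(Br)c(F)c1 | intermediate
18 | 3-bromo-2-fluoro-4,6-dimethoxybenzaldehyde | O=Cc1c(F)c(Br)c(OC)cc1OC | intermediate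
19 | 3-bromo-2-{[6-(3,5-dimethoxyphenoxy)-1-hydroxy-3,7,9-trimethoxydibenzo[b,d]furan-2-yl]oxy}-4,6-dimethoxybenzaldehyde | COc1cc2oc3c(Oc4cc(OC)cc(OC)c4)c(OC)cc(OC)c3c2c(O)c1Oc1c(C=O)c(OC)cc(OC)c1Br | intermediate
20 | core aldehyde: rings A, dioxin, B, furan, C fused as in the target; a1 CHO; OMe at a2, a4, b2, c3, c5; 3,5-dimethoxyphenoxy at c2 | O=Cc1c(OC)cc(OC)c2c1Oc1c(OC)cc3oc4c(Oc5cc(OC)cc(OC)c5)c(OC)cc(OC)c4c3c1O2 | intermediate
21 | core formate: as 20 with a1 O–CHO (not isolated) | O=COc1c(OC)cc(OC)c2c1Oc1c(OC)cc3oc4c(Oc5cc(OC)cc(OC)c5)c(OC)cc(OC)c4c3c1O2 | intermediate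
22 | core phenol: as 20 with a1 OH | Oc1c(OC)cc(OC)c2c1Oc1c(OC)cc3oc4c(Oc5cc(OC)cc(OC)c5)c(OC)cc(OC)c4c3c1O2 | intermediate
23 | 1-iodo-3,5-dimethoxybenzene | COc1cc(I)cc(OC)c1 | starting material
24 | nona-O-methylphlorofucofuroeckol A | COc1cc(OC)cc(Oc2c(OC)cc(OC)c3c2Oc2c(OC)cc4oc5c(Oc6cc(OC)cc(OC)c6)c(OC)cc(OC)c5c4c2O3)c1 | intermediate
25 | phlorofucofuroeckol A | Oc1cc(O)cc(Oc2c(O)cc(O)c3c2Oc2c(O)cc4oc5c(Oc6cc(O)cc(O)c6)c(O)cc(O)c5c4c2O3)c1 | target

## Step count and least certain steps

Total: 16 steps. Longest linear sequence: 13 steps (1 to 25 through steps 1–5, 7–9 and 12–16).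

**Step 7 (key step).** The C–I bond of 8 is electron-rich and flanked on both sides, so insertion of copper may be slow. Reductive deiodination, O-arylation of the dione or self-coupling of the phenoxide could then take over, and prolonged heating with carbonate could cost methanol from ring B. The fallback reverses the polarity of the coupling; it sets out from 7 and 10 and returns at 12. Dione 10 is O-methylated (Me3SiCHN2, MeOH/CH2Cl2, 0 °C) to (5RS)-3,5-dimethoxycyclohex-2-en-1-one F1 and iodinated at C-2 (NIS, MeCN, rt) to (5RS)-2-iodo-3,5-dimethoxycyclohex-2-en-1-one F2. Iodide 7 is converted by iodine–lithium exchange (n-BuLi, THF, −78 °C) and i-PrOBpin into 2-[3-(3,5-dimethoxyphenoxy)-4,6-dimethoxy-2-(methoxymethoxy)phenyl]-4,4,5,5-tetramethyl-1,3,2-dioxaborolane F3. Suzuki–Miyaura coupling of F2 with F3 (Pd(OAc)2, SPhos, K3PO4, toluene/H2O, 80 °C) should give (5RS)-2-[3-(3,5-dimethoxyphenoxy)-4,6-dimethoxy-2-(methoxymethoxy)phenyl]-3,5-dimethoxycyclohex-2-en-1-one F4. HCl in MeOH then removes the acetal, and the freed phenol displaces the enol ether methoxy group to close the furan, giving 12.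

**Step 12.** The wrong catechol oxygen (b6) may attack, or both may, and under base catechol 15 may be oxidized by traces of air; the substitution itself may be slow because the two methoxy groups weaken the activation by the formyl group. The fallback fixes the ring A oxygen on b1 before ring B is aromatic; it sets out from 13 and 1 and returns at 19. Aldehyde 1 is brominated beside the hydroxyl (NBS, MeCN, 0 °C) to 3-bromo-2-hydroxy-4,6-dimethoxybenzaldehyde F5. Mitsunobu etherification of 13 with F5 (PPh3, DIAD, THF, 0 °C) gives, with inversion, (2R*,3R*)-2-(2-bromo-6-formyl-3,5-dimethoxyphenoxy)-6-(3,5-dimethoxyphenoxy)-3,7,9-trimethoxy-3,4-dihydrodibenzo[b,d]furan-1(2H)-one F6. Soft enolization (TMSOTf, Et3N, CH2Cl2, 0 °C) gives the silyl dienol ether (3RS)-2-(2-bromo-6-formyl-3,5-dimethoxyphenoxy)-6-(3,5-dimethoxyphenoxy)-3,7,9-trimethoxy-1-(trimethylsilyloxy)-3,4-dihydrodibenzo[b,d]furan F7. DDQ (CH2Cl2, 0 °C) dehydrogenates ring B of F7, and the silyl group is lost on aqueous work-up, giving 19.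

**Step 13.** Before the copper-catalysed closure, the b6 phenoxide of 19 may attack the formyl-activated carbon a6 and transfer ring A from b1–O to b6–O (aryl migration through a spiro intermediate). This would scramble the orientation of ring A. Slow closure at the hindered bromide could also end in loss of bromine. The fallback removes the activating group first; it sets out from 19 and returns at 22. Dakin oxidation of 19 (30% H2O2, cat. H2SO4, MeOH, 0 °C to rt) passes through 3-bromo-2-{[6-(3,5-dimethoxyphenoxy)-1-hydroxy-3,7,9-trimethoxydibenzo[b,d]furan-2-yl]oxy}-4,6-dimethoxyphenyl formate F8, methanolysed in the flask, to the diphenol 2-(2-bromo-6-hydroxy-3,5-dimethoxyphenoxy)-6-(3,5-dimethoxyphenoxy)-3,7,9-trimethoxydibenzo[b,d]furan-1-ol F9. Ring A of F9 is no longer activated for aryl migration. Ullmann closure (CuI, N,N-dimethylglycine, Cs2CO3, dioxane, 90 °C) then gives 22 directly, because the a1 hydroxyl cannot reach a5.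

**Step 8.** The sodium enolate carries a methoxy group on the beta carbon, so E1cB loss of methoxide, followed by aromatization of ring B without its b2 oxygen, competes with oxygen transfer. Addition of the enolate to the sulfonimine by-product is a second possible loss. The fallback avoids a metal enolate; it sets out from 12 and returns at 13. Soft enolization (TMSOTf, Et3N, CH2Cl2, 0 °C) gives (3RS)-6-(3,5-dimethoxyphenoxy)-3,7,9-trimethoxy-1-(trimethylsilyloxy)-3,4-dihydrodibenzo[b,d]furan F10. Rubottom oxidation with dimethyldioxirane (acetone/CH2Cl2, −78 to 0 °C) gives (2S*,3R*)-6-(3,5-dimethoxyphenoxy)-3,7,9-trimethoxy-2-(trimethylsilyloxy)-3,4-dihydrodibenzo[b,d]furan-1(2H)-one F11. Aqueous citric acid in THF desilylates F11 to 13.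

**Step 11.** Deprotonation may occur between the two methoxy groups instead of beside fluorine, and intermolecular bromine–lithium exchange could move the bromine before the formamide is added. The fallback introduces the formyl group by electrophilic substitution; it sets out from 16 and returns at 18. Vilsmeier–Haack formylation of 16 (POCl3, DMF, 0 to 60 °C; aq. NaOAc) should give 2-fluoro-4,6-dimethoxybenzaldehyde F12 by attack para to a methoxy group. Bromination of F12 (NBS, MeCN, 0 °C to rt) at C-3, para to the C-6 methoxy group and beside fluorine, then gives 18.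

## Further compounds

F1 | step 7 | (5RS)-3,5-dimethoxycyclohex-2-en-1-one (racemic, one enantiomer drawn) | COC1=CC(=O)C[C@H](OC)C1
F2 | step 7 | (5RS)-2-iodo-3,5-dimethoxycyclohex-2-en-1-one (racemic, one enantiomer drawn) | COC1=C(I)C(=O)C[C@H](OC)C1
F3 | step 7 | 2-[3-(3,5-dimethoxyphenoxy)-4,6-dimethoxy-2-(methoxymethoxy)phenyl]-4,4,5,5-tetramethyl-1,3,2-dioxaborolane | COCOc1c(Oc2cc(OC)cc(OC)c2)c(OC)cc(OC)c1B1OC(C)(C)C(C)(C)O1
F4 | step 7 | (5RS)-2-[3-(3,5-dimethoxyphenoxy)-4,6-dimethoxy-2-(methoxymethoxy)phenyl]-3,5-dimethoxycyclohex-2-en-1-one (racemic, one enantiomer drawn) | COC1=C(c2c(OCOC)c(Oc3cc(OC)cc(OC)c3)c(OC)cc2OC)C(=O)C[C@H](OC)C1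
F5 | step 12 | 3-bromo-2-hydroxy-4,6-dimethoxybenzaldehyde | O=Cc1c(O)c(Br)c(OC)cc1OC
F6 | step 12 | (2R*,3R*)-2-(2-bromo-6-formyl-3,5-dimethoxyphenoxy)-6-(3,5-dimethoxyphenoxy)-3,7,9-trimethoxy-3,4-dihydrodibenzo[b,d]furan-1(2H)-one (racemic, cis; one enantiomer drawn) | CO[C@H]1[C@@H](Oc2c(C=O)c(OC)cc(OC)c2Br)C(=O)c2c(C1)oc1c(Oc3cc(OC)cc(OC)c3)c(OC)cc(OC)c21
F7 | step 12 | (3RS)-2-(2-bromo-6-formyl-3,5-dimethoxyphenoxy)-6-(3,5-dimethoxyphenoxy)-3,7,9-trimethoxy-1-(trimethylsilyloxy)-3,4-dihydrodibenzo[b,d]furan (racemic, one enantiomer drawn) | CO[C@H]1C(Oc2c(C=O)c(OC)cc(OC)c2Br)=C(O[Si](C)(C)C)c2c(C1)oc1c(Oc3cc(OC)cc(OC)c3)c(OC)cc(OC)c21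
F8 | step 13 | 3-bromo-2-{[6-(3,5-dimethoxyphenoxy)-1-hydroxy-3,7,9-trimethoxydibenzo[b,d]furan-2-yl]oxy}-4,6-dimethoxyphenyl formate | COc1cc2oc3c(Oc4cc(OC)cc(OC)c4)c(OC)cc(OC)c3c2c(O)c1Oc1c(OC=O)c(OC)cc(OC)c1Br
F9 | step 13 | 2-(2-bromo-6-hydroxy-3,5-dimethoxyphenoxy)-6-(3,5-dimethoxyphenoxy)-3,7,9-trimethoxydibenzo[b,d]furan-1-ol | COc1cc2oc3c(Oc4cc(OC)cc(OC)c4)c(OC)cc(OC)c3c2c(O)c1Oc1c(O)c(OC)cc(OC)c1Br
F10 | step 8 | (3RS)-6-(3,5-dimethoxyphenoxy)-3,7,9-trimethoxy-1-(trimethylsilyloxy)-3,4-dihydrodibenzo[b,d]furan (racemic, one enantiomer drawn) | CO[C@H]1C=C(O[Si](C)(C)C)c2c(C1)oc1c(Oc3cc(OC)cc(OC)c3)c(OC)cc(OC)c21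
F11 | step 8 | (2S*,3R*)-6-(3,5-dimethoxyphenoxy)-3,7,9-trimethoxy-2-(trimethylsilyloxy)-3,4-dihydrodibenzo[b,d]furan-1(2H)-one (racemic, trans; one enantiomer drawn) | CO[C@H]1[C@H](O[Si](C)(C)C)C(=O)c2c(C1)oc1c(Oc3cc(OC)cc(OC)c3)c(OC)cc(OC)c21
F12 | step 11 | 2-fluoro-4,6-dimethoxybenzaldehyde | O=Cc1c(F)cc(OC)cc1OC
A1 | alternative 1 | protected target with one free hydroxyl and one ethoxy group on each ring P | CCOc1cc(O)cc(Oc2c(OC)cc(OC)c3c2Oc2c(OC)cc4oc5c(Oc6cc(O)cc(OCC)c6)c(OC)cc(OC)c5c4c2O3)c1
A2 | alternative 1 | pentamethylated core with ethynyl ethers at a1–O and c2–O | C#COc1c(OC)cc(OC)c2c1Oc1c(OC)cc3oc4c(OC#C)c(OC)cc(OC)c4c3c1O2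
A3 | alternative 1 | 3-ethoxycyclobut-2-en-1-one | CCOC1=CC(=O)C1
A4 | alternative 2 | protected target with free c3 and c5 hydroxyls | COc1cc(OC)cc(Oc2c(OC)cc(OC)c3c2Oc2c(OC)cc4oc5c(Oc6cc(OC)cc(OC)c6)c(O)cc(O)c5c4c2O3)c1
A5 | alternative 2 | benzofuran keto ester: 1-(3,5-dimethoxyphenoxy)-2-oxopropyl on furan C-2, methyl ester on furan C-3, dioxin and rings A and P1 complete (racemic, one enantiomer drawn) | COc1cc(OC)cc(Oc2c(OC)cc(OC)c3c2Oc2c(OC)cc4oc([C@H](Oc5cc(OC)cc(OC)c5)C(C)=O)c(C(=O)OC)c4c2O3)c1
A6 | alternative 3 | dibenzofuran with free b1, c3 and c5 hydroxyls and the ring A bromide | COc1cc2oc3c(Oc4cc(OC)cc(OC)c4)c(O)cc(O)c3c2c(Oc2c(OC)cc(OC)c(Oc3cc(OC)cc(OC)c3)c2Br)c1O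
A7 | alternative 3 | 2-[2-bromo-3-(3,5-dimethoxyphenoxy)-4,6-dimethoxyphenoxy]-6-methoxy-1,4-benzoquinone | COC1=CC(=O)C=C(Oc2c(OC)cc(OC)c(Oc3cc(OC)cc(OC)c3)c2Br)C1=O
A8 | alternative 3 | 2-(3,5-dimethoxyphenoxy)benzene-1,3,5-triol | Oc1cc(O)c(Oc2cc(OC)cc(OC)c2)c(O)c1
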